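**Retrosynthetic overview**

1. The strategy rests on ring B, the arene on C3: its C2' and C5' carry para oxygens, C4' carries OMe, and C3' and C6' carry H. This maps onto methyl semisquarate 3: ketene carbonyl → C2'–O, carbinol carbon → C5'–O, enol ether carbon → C4'–OMe, ring CH → C3'. C1' and C6' come from an alkene.
2. Target 19 ← silyl ether 18 (fluoride) ← hydroquinone 17 (two O-methylations).
3. 17 ← 4-alkenyl-4-hydroxycyclobutenone 14 by thermal ring expansion. Ring B is the only ring made; ring A is bought in aldehyde 4.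
4. 14 ← (E)-alkenyllithium 13 (from vinyl iodide 12) + semisquarate 3 (from dimethyl squarate 1).
5. 12 ← aldehyde 11 (Takai) ← alcohol 10 (carboalumination–oxidation of 7 sets C3 as S) ← 6 (allylboration of 4 sets C1 as R).

Key step: step 8

Assumption: the carbonyl of a 3-alkoxycyclobutene-1,2-dione next to the alkoxy-bearing carbon is taken as the more electrophilic one, and the sense of induction of the allylborane and of the zirconocene is taken from their behaviour with benzaldehyde and with simple 1-alkenes.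

**Route**

Step 1
Reactants: 1 dimethyl squarate
Product: 3 methyl semisquarate (3-methoxycyclobut-3-ene-1,2-dione), via hydroxycyclobutenone 2 (not isolated)
Conditions: LiAlH(OtBu)3 (1.05 equiv), THF, −78 to −20 °C; then 2 M HCl, CH2Cl2, 0 °C to rt
Reagents that add atoms: water, O
Why: Single 1,2-hydride reduction of one squarate carbonyl, then acid-induced ionisation of the carbinol, hydration of the allyl cation at the methoxy-bearing terminus and loss of methanol, is the established reduction–hydrolysis route from squarate diesters to semisquarates; no stereocentre persists.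

Step 2
Reactants: 4 2,4,5-trimethoxybenzaldehyde
Product: 6 (1R)-1-(2,4,5-trimethoxyphenyl)but-3-en-1-ol, via borinate 5 (not isolated)
Conditions: (+)-Ipc2B(allyl) (1.2 equiv), Et2O, −78 °C; then 3 M NaOH, 30% H2O2, 0 °C to rt
Reagents that add atoms: (+)-B-allyldiisopinocampheylborane, C=CCB([C@H]1C[C@H]2C[C@@H]([C@@H]1C)C2(C)C)[C@H]1C[C@H]2C[C@@H]([C@@H]1C)C2(C)C
Why: Brown asymmetric allylboration through a closed chair transition state, in which the isopinocampheyl groups derived from (−)-α-pinene send the allyl group to the Re face of the aryl aldehyde (the sense known for benzaldehyde), sets C1 as R, and the alkaline peroxide work-up cleaves the borinate without harming the electron-rich arene.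

Step 3
Reactants: 6 (1R)-1-(2,4,5-trimethoxyphenyl)but-3-en-1-ol
Product: 7 tert-butyldimethyl{[(1R)-1-(2,4,5-trimethoxyphenyl)but-3-en-1-yl]oxy}silane
Conditions: TBSCl, imidazole, DMF, rt
Reagents that add atoms: tert-butyldimethylsilyl chloride, CC(C)(C)[Si](C)(C)Cl
Why: Imidazole-promoted silylation of a secondary alcohol gives a benzylic silyl ether that should withstand the organometallic, oxidative and thermal steps ahead and is removed by fluoride at the end; the stereocentre is not involved.

Step 4
Reactants: 7 tert-butyldimethyl{[(1R)-1-(2,4,5-trimethoxyphenyl)but-3-en-1-yl]oxy}silane, 8 trimethylaluminium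
Product: 10 (2S,4R)-4-[(tert-butyldimethylsilyl)oxy]-2-methyl-4-(2,4,5-trimethoxyphenyl)butan-1-ol, via alkylalane 9 (not isolated)
Conditions: Me3Al (3 equiv), (+)-bis(1-neomenthylindenyl)zirconium dichloride (5 mol %), methylaluminoxane (MeAlO)n, CH2Cl2, 0 °C to rt; then dry O2, 0 °C to rt; aq NaOH
Reagents that add atoms: trimethylaluminium 8, C[Al](C)C; dioxygen, O=O
Why: Zirconium-catalysed asymmetric carboalumination of the terminal alkene (ZACA reaction) puts methyl on the internal carbon and aluminium on the terminal carbon under control of the chiral zirconocene, the (+)-catalyst being chosen for the 2S centre because the (−)-catalyst gives (R)-2-methylalkan-1-ols from simple 1-alkenes, and O2 oxidation of the C–Al bond gives the primary alcohol, any minor C2 epimer being a diastereomer that should be removable by chromatography.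

Step 5
Reactants: 10 (2S,4R)-4-[(tert-butyldimethylsilyl)oxy]-2-methyl-4-(2,4,5-trimethoxyphenyl)butan-1-ol
Product: 11 (2S,4R)-4-[(tert-butyldimethylsilyl)oxy]-2-methyl-4-(2,4,5-trimethoxyphenyl)butanal
Conditions: Dess–Martin periodinane, NaHCO3, CH2Cl2, 0 °C to rt; used at once
Reagents that add atoms: none
Why: Dess–Martin oxidation under bicarbonate buffer turns the primary alcohol into the aldehyde under neutral, non-enolising conditions, so the α-methyl centre and the acid-sensitive benzylic silyl ether should survive.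

Step 6
Reactants: 11 (2S,4R)-4-[(tert-butyldimethylsilyl)oxy]-2-methyl-4-(2,4,5-trimethoxyphenyl)butanal
Product: 12 tert-butyl{[(1R,3S,4E)-5-iodo-3-methyl-1-(2,4,5-trimethoxyphenyl)pent-4-en-1-yl]oxy}dimethylsilane
Conditions: CrCl2 (6 equiv), CHI3 (2 equiv), THF, 0 °C to rt, dark
Reagents that add atoms: iodoform, IC(I)I
Why: Takai iodo-olefination, in which the geminal dichromium species formed from iodoform and divalent chromium adds to the aldehyde and eliminates to the (E)-vinyl iodide, is non-basic and should leave the adjacent stereocentre and the silyl ether intact.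

Step 7
Reactants: 12 tert-butyl{[(1R,3S,4E)-5-iodo-3-methyl-1-(2,4,5-trimethoxyphenyl)pent-4-en-1-yl]oxy}dimethylsilane, 3 methyl semisquarate
Product: 14 4-{(1E,3S,5R)-5-[(tert-butyldimethylsilyl)oxy]-3-methyl-5-(2,4,5-trimethoxyphenyl)pent-1-en-1-yl}-4-hydroxy-3-methoxycyclobut-2-en-1-one, via alkenyllithium 13 (not isolated)
Conditions: t-BuLi (2.05 equiv), Et2O, −78 °C; then cannula into 3 (1.3 equiv), THF, −78 °C; aq NH4Cl at −78 °C; chromatography on base-washed silica
Reagents that add atoms: none
Why: Lithium–iodine exchange with two equivalents of t-BuLi gives the alkenyllithium with retention of the E geometry, and its 1,2-addition is expected at the ketone-like carbonyl next to the methoxy-bearing carbon, not at the vinylogous ester carbonyl, as for organolithium additions to other 3-alkoxycyclobutenediones; the new ring carbinol centre forms as a mixture that is of no consequence because it is destroyed in step 8.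

Step 8
Reactants: 14 4-{(1E,3S,5R)-5-[(tert-butyldimethylsilyl)oxy]-3-methyl-5-(2,4,5-trimethoxyphenyl)pent-1-en-1-yl}-4-hydroxy-3-methoxycyclobut-2-en-1-one
Product: 17 2-{(2S,4R)-4-[(tert-butyldimethylsilyl)oxy]-4-(2,4,5-trimethoxyphenyl)butan-2-yl}-5-methoxybenzene-1,4-diol, via dienylketene 15 (not isolated), via cyclohexadienone 16 (not isolated)
Conditions: degassed toluene, 110 °C, Ar; concentrated under Ar and used directly
Reagents that add atoms: none
Why: Heating opens the cyclobutenone by conrotatory 4π electrocyclic cleavage of the bond between the carbonyl carbon and the carbinol carbon, and the donor hydroxyl rotates outward so that the alkenyl group lies inward, cis to the ketene, in dienylketene 15. Ring B is then closed by a thermal disrotatory 6π electrocyclisation in which the ketene carbon bonds to the distal alkene carbon (the one bearing the side-chain stereocentre), giving cyclohexa-2,4-dienone 16, and enolisation of its ring CH aromatises it to hydroquinone 17. This is the known thermal ring expansion of 4-alkenyl-4-hydroxycyclobutenones to hydroquinones (Moore rearrangement), applied here to a 2-unsubstituted 3-methoxy member. No stereocentre is created: the sp3 ring carbon of 16 is lost on aromatisation, both epimers of 14 at the ring carbinol carbon converge, and the 3S and 5R centres of the side chain take part in no bond that is made or broken. The step needs outward rotation of the hydroxyl, which its lone-pair donation secures, and the 2,5-dihydroxy-4-methoxy pattern, which is fixed by the carbonyl attacked in step 7; the E alkene keeps the bulky side chain on the outside of the closing triene. Neutral, metal-free conditions should spare the benzylic silyl ether, and exclusion of air keeps 17 from oxidising to the quinone.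

Step 9
Reactants: 17 2-{(2S,4R)-4-[(tert-butyldimethylsilyl)oxy]-4-(2,4,5-trimethoxyphenyl)butan-2-yl}-5-methoxybenzene-1,4-diol
Product: 18 tert-butyl{[(1R,3S)-1,3-bis(2,4,5-trimethoxyphenyl)butyl]oxy}dimethylsilane
Conditions: MeI (excess), K2CO3, degassed DMF, rt, Ar
Reagents that add atoms: iodomethane, CI
Why: Williamson O-methylation of both phenoxides under exclusion of oxygen caps the oxidation-prone hydroquinone as its dimethyl ether and completes the 2,4,5-trimethoxy pattern of ring B; no stereocentre is touched.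

Step 10
Reactants: 18 tert-butyl{[(1R,3S)-1,3-bis(2,4,5-trimethoxyphenyl)butyl]oxy}dimethylsilane
Product: 19 (1R,3S)-1,3-bis(2,4,5-trimethoxyphenyl)butan-1-ol
Conditions: Bu4NF, THF, 0 °C to rt
Reagents that add atoms: none
Why: Fluoride-mediated cleavage of the Si–O bond frees the benzylic alcohol under basic conditions that avoid ionisation at the electron-rich benzylic carbon, so both stereocentres are retained.

**Compound list**

1 | dimethyl squarate (3,4-dimethoxycyclobut-3-ene-1,2-dione) | COC1=C(OC)C(=O)C1=O | starting material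
2 | 4-hydroxy-2,3-dimethoxycyclobut-2-en-1-one (racemic, present as its alkoxide until acidification) | COC1=C(OC)C(=O)C1O | intermediate
3 | 3-methoxycyclobut-3-ene-1,2-dione (methyl semisquarate) | COC1=CC(=O)C1=O | intermediate
4 | 2,4,5-trimethoxybenzaldehyde | COc1cc(OC)c(C=O)cc1OC | starting material
5 | (1R)-1-(2,4,5-trimethoxyphenyl)but-3-en-1-yl diisopinocampheylborinate | COc1cc(OC)c([C@H](OB([C@H]2C[C@H]3C[C@@H]([C@@H]2C)C3(C)C)[C@H]2C[C@H]3C[C@@H]([C@@H]2C)C3(C)C)CC=C)cc1OC | intermediate
6 | (1R)-1-(2,4,5-trimethoxyphenyl)but-3-en-1-ol | COc1cc(OC)c([C@H](O)CC=C)cc1OC | intermediate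
7 | tert-butyldimethyl{[(1R)-1-(2,4,5-trimethoxyphenyl)but-3-en-1-yl]oxy}silane | COc1cc(OC)c([C@H](O[Si](C)(C)C(C)(C)C)CC=C)cc1OC | intermediate
8 | trimethylaluminium | C[Al](C)C | starting material
9 | {(2S,4R)-4-[(tert-butyldimethylsilyl)oxy]-2-methyl-4-(2,4,5-trimethoxyphenyl)butyl}dimethylalumane | COc1cc(OC)c([C@H](O[Si](C)(C)C(C)(C)C)C[C@H](C)C[Al](C)C)cc1OC | intermediate
10 | (2S,4R)-4-[(tert-butyldimethylsilyl)oxy]-2-methyl-4-(2,4,5-trimethoxyphenyl)butan-1-ol | COc1cc(OC)c([C@H](O[Si](C)(C)C(C)(C)C)C[C@H](C)CO)cc1OC | intermediate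
11 | (2S,4R)-4-[(tert-butyldimethylsilyl)oxy]-2-methyl-4-(2,4,5-trimethoxyphenyl)butanal | COc1cc(OC)c([C@H](O[Si](C)(C)C(C)(C)C)C[C@H](C)C=O)cc1OC | intermediate
12 | tert-butyl{[(1R,3S,4E)-5-iodo-3-methyl-1-(2,4,5-trimethoxyphenyl)pent-4-en-1-yl]oxy}dimethylsilane | COc1cc(OC)c([C@H](O[Si](C)(C)C(C)(C)C)C[C@H](C)/C=C/I)cc1OC | intermediate
13 | {(1E,3S,5R)-5-[(tert-butyldimethylsilyl)oxy]-3-methyl-5-(2,4,5-trimethoxyphenyl)pent-1-en-1-yl}lithium | COc1cc(OC)c([C@H](O[Si](C)(C)C(C)(C)C)C[C@H](C)/C=C/[Li])cc1OC | intermediate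
14 | 4-{(1E,3S,5R)-5-[(tert-butyldimethylsilyl)oxy]-3-methyl-5-(2,4,5-trimethoxyphenyl)pent-1-en-1-yl}-4-hydroxy-3-methoxycyclobut-2-en-1-one (both epimers at the ring carbinol carbon) | COC1=CC(=O)C1(O)/C=C/[C@@H](C)C[C@@H](O[Si](C)(C)C(C)(C)C)c1cc(OC)c(OC)cc1OC | intermediate
15 | (3Z,5E,7S,9R)-9-[(tert-butyldimethylsilyl)oxy]-4-hydroxy-3-methoxy-7-methyl-9-(2,4,5-trimethoxyphenyl)nona-1,3,5-trien-1-one | O=C=C/C(OC)=C(\C=C\[C@@H](C)C[C@@H](O[Si](C)(C)C(C)(C)C)c1cc(OC)c(OC)cc1OC)O | intermediate
16 | 6-{(2S,4R)-4-[(tert-butyldimethylsilyl)oxy]-4-(2,4,5-trimethoxyphenyl)butan-2-yl}-4-hydroxy-3-methoxycyclohexa-2,4-dien-1-one (ring CH as either epimer) | COC1=CC(=O)C(C=C1O)[C@@H](C)C[C@@H](O[Si](C)(C)C(C)(C)C)c1cc(OC)c(OC)cc1OC | intermediate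
17 | 2-{(2S,4R)-4-[(tert-butyldimethylsilyl)oxy]-4-(2,4,5-trimethoxyphenyl)butan-2-yl}-5-methoxybenzene-1,4-diol | COc1cc(OC)c([C@H](O[Si](C)(C)C(C)(C)C)C[C@H](C)c2cc(O)c(OC)cc2O)cc1OC | intermediate
18 | tert-butyl{[(1R,3S)-1,3-bis(2,4,5-trimethoxyphenyl)butyl]oxy}dimethylsilane | COc1cc(OC)c([C@H](O[Si](C)(C)C(C)(C)C)C[C@H](C)c2cc(OC)c(OC)cc2OC)cc1OC | intermediate
19 | (1R,3S)-1,3-bis(2,4,5-trimethoxyphenyl)butan-1-ol | COc1cc(OC)c([C@H](O)C[C@H](C)c2cc(OC)c(OC)cc2OC)cc1OC | target

**Step count**

Total: 10 steps. Longest linear sequence: 9 steps (steps 2 to 10, from aldehyde 4); step 1 is a one-step side branch.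

**Steps most likely to fail, with fallbacks**

Step 8 (key step). The free tertiary hydroxyl may add to the ketene and divert material to a butenolide. The hydroquinone may oxidise in air. The benzylic silyl ether may ionise at 110 °C next to the new ortho phenol and close a chroman. The fallback removes the hydroxyl before the ring expansion and sets out from 12 and 3. The lithiation and addition are run as in step 7, but the lithium alkoxide is quenched at −78 °C with methyl triflate. This gives 4-{(1E,3S,5R)-5-[(tert-butyldimethylsilyl)oxy]-3-methyl-5-(2,4,5-trimethoxyphenyl)pent-1-en-1-yl}-3,4-dimethoxycyclobut-2-en-1-one F8. Heating F8 in toluene should give, by the same ring opening (methoxy also rotates outward and cannot add to the ketene) and 6π closure, the air-stable monophenol 2-{(2S,4R)-4-[(tert-butyldimethylsilyl)oxy]-4-(2,4,5-trimethoxyphenyl)butan-2-yl}-4,5-dimethoxyphenol F9. One O-methylation of F9 (MeI, K2CO3, DMF) comes back to the route at 18.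

Step 4. Facial selectivity of the carbometalation may be poor on this branched, Lewis-basic substrate, and Me3Al may ionise the electron-rich benzylic silyl ether. The fallback sets the methyl centre by auxiliary control and sets out from 7.
- Hydroboration of 7 (9-BBN, THF; then NaOH, H2O2) gives (4R)-4-[(tert-butyldimethylsilyl)oxy]-4-(2,4,5-trimethoxyphenyl)butan-1-ol F1.
- Dess–Martin oxidation and then NaClO2, NaH2PO4 and 2-methylbut-2-ene give (4R)-4-[(tert-butyldimethylsilyl)oxy]-4-(2,4,5-trimethoxyphenyl)butanoic acid F2.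
- The mixed pivalic anhydride (pivaloyl chloride, Et3N) is acylated with lithiated (4S)-4-benzyl-1,3-oxazolidin-2-one to give (4S)-4-benzyl-3-{(4R)-4-[(tert-butyldimethylsilyl)oxy]-4-(2,4,5-trimethoxyphenyl)butanoyl}-1,3-oxazolidin-2-one F3.
- Evans methylation (NaHMDS, MeI, THF, −78 °C; the Z enolate is alkylated on the face away from the benzyl group) gives (4S)-4-benzyl-3-{(2S,4R)-4-[(tert-butyldimethylsilyl)oxy]-2-methyl-4-(2,4,5-trimethoxyphenyl)butanoyl}-1,3-oxazolidin-2-one F4.
- Reductive removal of the auxiliary with LiBH4 (THF, MeOH, 0 °C) comes back to the route at 10.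

Step 7. The hard, basic alkenyllithium may transfer a proton, may displace methoxide by addition–elimination at the methoxy-bearing carbon, or may be formed with partial loss of alkene geometry. The fallback uses a less basic acetylide made by deprotonation and sets out from 11.
- Ohira–Bestmann homologation (dimethyl (1-diazo-2-oxopropyl)phosphonate, K2CO3, MeOH, 0 °C) gives tert-butyldimethyl{[(1R,3S)-3-methyl-1-(2,4,5-trimethoxyphenyl)pent-4-yn-1-yl]oxy}silane F5.
- Deprotonation (n-BuLi, THF, −78 °C) and addition to 3 give 4-{(3S,5R)-5-[(tert-butyldimethylsilyl)oxy]-3-methyl-5-(2,4,5-trimethoxyphenyl)pent-1-yn-1-yl}-4-hydroxy-3-methoxycyclobut-2-en-1-one F6.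
- Thermolysis of F6 in refluxing toluene or p-xylene (the known ring expansion of 4-alkynyl-4-hydroxycyclobutenones through an enynylketene and a ring diradical) should give 2-{(2S,4R)-4-[(tert-butyldimethylsilyl)oxy]-4-(2,4,5-trimethoxyphenyl)butan-2-yl}-5-methoxycyclohexa-2,5-diene-1,4-dione F7.
- Reduction of F7 with aqueous Na2S2O4 under argon comes back to the route at 17, which is methylated at once as in step 9.

**Further compounds**

F1 | step 4 | (4R)-4-[(tert-butyldimethylsilyl)oxy]-4-(2,4,5-trimethoxyphenyl)butan-1-ol | COc1cc(OC)c([C@H](O[Si](C)(C)C(C)(C)C)CCCO)cc1OC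
F2 | step 4 | (4R)-4-[(tert-butyldimethylsilyl)oxy]-4-(2,4,5-trimethoxyphenyl)butanoic acid | COc1cc(OC)c([C@H](O[Si](C)(C)C(C)(C)C)CCC(=O)O)cc1OC
F3 | step 4 | (4S)-4-benzyl-3-{(4R)-4-[(tert-butyldimethylsilyl)oxy]-4-(2,4,5-trimethoxyphenyl)butanoyl}-1,3-oxazolidin-2-one | COc1cc(OC)c([C@H](O[Si](C)(C)C(C)(C)C)CCC(=O)N2[C@@H](Cc3ccccc3)COC2=O)cc1OC
F4 | step 4 | (4S)-4-benzyl-3-{(2S,4R)-4-[(tert-butyldimethylsilyl)oxy]-2-methyl-4-(2,4,5-trimethoxyphenyl)butanoyl}-1,3-oxazolidin-2-one | COc1cc(OC)c([C@H](O[Si](C)(C)C(C)(C)C)C[C@H](C)C(=O)N2[C@@H](Cc3ccccc3)COC2=O)cc1OC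
F5 | step 7 | tert-butyldimethyl{[(1R,3S)-3-methyl-1-(2,4,5-trimethoxyphenyl)pent-4-yn-1-yl]oxy}silane | COc1cc(OC)c([C@H](O[Si](C)(C)C(C)(C)C)C[C@H](C)C#C)cc1OC
F6 | step 7 | 4-{(3S,5R)-5-[(tert-butyldimethylsilyl)oxy]-3-methyl-5-(2,4,5-trimethoxyphenyl)pent-1-yn-1-yl}-4-hydroxy-3-methoxycyclobut-2-en-1-one | COC1=CC(=O)C1(O)C#C[C@@H](C)C[C@@H](O[Si](C)(C)C(C)(C)C)c1cc(OC)c(OC)cc1OC
F7 | step 7 | 2-{(2S,4R)-4-[(tert-butyldimethylsilyl)oxy]-4-(2,4,5-trimethoxyphenyl)butan-2-yl}-5-methoxycyclohexa-2,5-diene-1,4-dione | COC1=CC(=O)C(=CC1=O)[C@@H](C)C[C@@H](O[Si](C)(C)C(C)(C)C)c1cc(OC)c(OC)cc1OC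
F8 | step 8 | 4-{(1E,3S,5R)-5-[(tert-butyldimethylsilyl)oxy]-3-methyl-5-(2,4,5-trimethoxyphenyl)pent-1-en-1-yl}-3,4-dimethoxycyclobut-2-en-1-one | COC1=CC(=O)C1(OC)/C=C/[C@@H](C)C[C@@H](O[Si](C)(C)C(C)(C)C)c1cc(OC)c(OC)cc1OC
F9 | step 8 | 2-{(2S,4R)-4-[(tert-butyldimethylsilyl)oxy]-4-(2,4,5-trimethoxyphenyl)butan-2-yl}-4,5-dimethoxyphenol | COc1cc(OC)c([C@H](O[Si](C)(C)C(C)(C)C)C[C@H](C)c2cc(OC)c(OC)cc2O)cc1OC
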